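| setting | maple | ash | flask |
|---|---|---|---|
| starting material | 0.10 M | 0.10 M | 0.10 M |
| coupling partner | 0.40 equiv | 0.60 equiv | 0.800 equiv |
| free catalyst | 0.67 mol% | 0.67 mol% | 0.67 mol% |
| remark | run made earlier | run made earlier |  |

- maple (time / min: product / %): 1.00: 0.2; 2.00: 2.5; 5.00: 8.2; 12.0: 14.4
- ash (time / min: product / %): 3.00: 3.9; 6.00: 9.7; 10.0: 11.4; 12.0: 16.4

(scatter of a reading: 1 percentage point)

- apparent order in coupling partner when 30% of the starting material are converted (percent change of the rate of making product for one percent more coupling partner charged)
- factor on the rate of making product when 30% of the starting material are converted if coupling partner is charged twice over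

- the numbers in the tables scatter by 1 percentage point (one standard deviation)

A conversion of 30% in the flask spends 37.5% of the coupling partner charged, if each product takes one partner. That gives 1.60 for the gearing, the charge over what this count leaves. If, at a fixed conversion of starting material and with one partner per product, the rate goes with the partner left to some order and the charge changes nothing else, the order in the charge is that order times the gearing.

Turn the question round: suppose the rate in the two runs and in the flask simply followed the partner left, which for the flask means order 1.60 and a factor of 2.60 on doubling. Ash, with 1.50 times the charge of maple, should then have reached about 21.6% at 12.0 min. It read 16.4%, which is 5.2 percentage points short, with a scatter of 1 point. Indifference to the partner needs a gap of 2 points to close, so these two readings stand nearer that side.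

Our own reckoning takes the order read from the product of the two runs at that time, 0.321, and divides it by the gearing of ash at its last reading, 1.38. This gives 0.233 as a reading. For the flask it means order 0.373 and factor 1.25. The forecast stands lower, at 0.25 and 1.12, holding that “the order is low”.

The flask gives order 0.79 and factor 1.34.

    coupling partner + free catalyst → catalyst intermediate A (k = 134 L mol⁻¹ min⁻¹)
    starting material + catalyst intermediate A ⇌ catalyst intermediate B (K = 3.40 L mol⁻¹, k = 33.6 L mol⁻¹ min⁻¹)
    catalyst intermediate B → free catalyst + product (k = 277 min⁻¹)
    coupling partner → decomposed reagent (k = 0.0183 min⁻¹)

Our gearing of 1.60 counted one partner per product, but at 6.72 min the flask's coupling partner goes to catalyst intermediate A 1.3 times as fast as to decomposed reagent, and at 15.0 min, with product at 21.0%, 53% of the charge is left unbound where the count gives 73.8%. At 150 min the flask holds 0% of its coupling partner, with product at 50.5% and starting material at 49.5%.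

(The earlier runs and the new flask stem from a simulated flask with constants of no real substance; noise was put on by code.)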